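The cyclohexene of the acyl half (ring B; C1′ carries CH2OH (C7′), C2′ is the ring CH=, C3′ carries the acrylate, C4′ the isopropyl group) is made by closing the C1′=C2′ bond through an intramolecular Horner–Wadsworth–Emmons olefination. The precursor, an open-chain γ-nitro aldehyde bearing a phosphonoacetate, is assembled in the same flask from a silyloxypropanal, a nitroalkene and a phosphonoacrylate, so one operation sets the trans C3′/C4′ pair and delivers ring B as its C1′ ester. The step exploits the C1′=C2′–C7′ enoate retron and the unsubstituted C5′, which carries a traceless nitro group. The hydroxy lactone half comes from (R)-cryptone; carboxylate opening of a spiro-epoxide joins the halves.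

Key step: step 2

Remark: the nitro-bearing carbon of 8 and 9 (and of F1, F2) should form as both epimers and is drawn without a stereodescriptor, because step 3 deletes this centre.
Remark: ring A is the cyclohexane and ring C the seven-membered lactone of the alcohol half. Q denotes the acyl group of acid 17, (2E)-2-{[(4-methoxybenzyl)oxy]methyl}-3-[(1R,6R)-3-{[(4-methoxybenzyl)oxy]methyl}-6-(propan-2-yl)cyclohex-2-en-1-yl]prop-2-enoyl.

Step 1
Reactants: 1 2-methylpropanal; 2 nitromethane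
Product: 4 (E)-3-methyl-1-nitrobut-1-ene, via nitro alcohol 3 (not isolated)
Conditions: Et3N (10 mol%), excess 2, 0 °C → rt; then MsCl, Et3N, CH2Cl2, 0 °C
Reagents that add atoms: none
Why: Henry (nitroaldol) addition followed by mesylation and base-induced elimination should give the conjugated nitroalkene in its favoured E geometry.

Step 2
Reactants: 4 (E)-3-methyl-1-nitrobut-1-ene; 5 3-[(tert-butyldimethylsilyl)oxy]propanal; 6 ethyl 2-(diethoxyphosphoryl)acrylate
Product: 9 ethyl (3S,4R,5RS)-3-({[tert-butyl(dimethyl)silyl]oxy}methyl)-5-nitro-4-(propan-2-yl)cyclohex-1-ene-1-carboxylate, via γ-nitro aldehyde 7 (not isolated), via phosphonate adduct 8 (not isolated)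
Conditions: (S)-α,α-diphenylprolinol trimethylsilyl ether (10 mol%), ClCH2CO2H (20 mol%), CH2Cl2, rt; then 6, Cs2CO3, 0 °C; then EtOH, rt
Reagents that add atoms: none
Why: The amine turns 5 into its E-enamine, whose face next to the diphenyl(silyloxy)methyl group is blocked, and Michael addition to 4 through the synclinal transition state gives the syn adduct 7; Cs2CO3 then deprotonates the nitro-bearing carbon, the nitronate adds to 6 (C5′–C6′ bond), and the phosphonate carbanion of 8 closes ring B by intramolecular Horner–Wadsworth–Emmons olefination of the aldehyde, forming C1′=C2′. The closest known reaction type is the one-pot amine-catalysed Michael / nitro-Michael / Horner–Wadsworth–Emmons annulation of an aldehyde, a nitroalkene and a 2-phosphonoacrylate to a 5-nitrocyclohex-1-ene-1-carboxylate. The six-membered ring closes in the 6-exo-trig mode (carbanion addition to the formyl group) followed by syn elimination of diethyl phosphate, which places the double bond at C1′=C2′ with the ester carbon C7′ on C1′. The new stereocentres C3′ and C4′ are controlled by the catalyst (enamine face) and by the acyclic synclinal transition state (syn adduct, which becomes the trans pair on the ring), while the nitro-bearing C5′ forms unselectively and is removed in step 3. The step needs deprotonation at the nitro carbon without epimerisation of the aldehyde α-centre, and cyclisation instead of intermolecular olefination; the acidity gap between nitroalkane and aldehyde α-hydrogen, the low temperature and the six-atom tether secure this, and ethanol should return stalled β-hydroxyphosphonates to the product.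

Step 3
Reactants: 9 ethyl (3S,4R,5RS)-3-({[tert-butyl(dimethyl)silyl]oxy}methyl)-5-nitro-4-(propan-2-yl)cyclohex-1-ene-1-carboxylate
Product: 10 ethyl (3R,4R)-3-({[tert-butyl(dimethyl)silyl]oxy}methyl)-4-(propan-2-yl)cyclohex-1-ene-1-carboxylate
Conditions: Bu3SnH (5 equiv), AIBN, toluene, 110 °C
Reagents that add atoms: none
Why: Radical denitration (stannyl radical addition to the nitro group, C–N homolysis, hydrogen transfer from Bu3SnH) is established for secondary nitro groups on cyclohexene rings and leaves C3 and C4 untouched.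

Step 4
Reactants: 10 ethyl (3R,4R)-3-({[tert-butyl(dimethyl)silyl]oxy}methyl)-4-(propan-2-yl)cyclohex-1-ene-1-carboxylate
Product: 11 [(3R,4R)-3-({[tert-butyl(dimethyl)silyl]oxy}methyl)-4-(propan-2-yl)cyclohex-1-en-1-yl]methanol
Conditions: i-Bu2AlH (2.5 equiv), CH2Cl2, −78 °C
Reagents that add atoms: none
Why: Hydride reduction of the conjugated ester by 1,2-addition should give the allylic alcohol while the silyl ether is inert.

Step 5
Reactants: 11 [(3R,4R)-3-({[tert-butyl(dimethyl)silyl]oxy}methyl)-4-(propan-2-yl)cyclohex-1-en-1-yl]methanol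
Product: 12 tert-butyl{[(1R,6R)-3-{[(4-methoxybenzyl)oxy]methyl}-6-(propan-2-yl)cyclohex-2-en-1-yl]methoxy}dimethylsilane
Conditions: NaH, 4-methoxybenzyl chloride, Bu4NI (cat.), THF/DMF, 0 °C → rt
Reagents that add atoms: 4-methoxybenzyl chloride (COc1ccc(CCl)cc1)
Why: Williamson etherification of the primary allylic alkoxide; the TBS ether is stable to NaH and too remote for silyl migration.

Step 6
Reactants: 12 tert-butyl{[(1R,6R)-3-{[(4-methoxybenzyl)oxy]methyl}-6-(propan-2-yl)cyclohex-2-en-1-yl]methoxy}dimethylsilane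
Product: 13 [(1R,6R)-3-{[(4-methoxybenzyl)oxy]methyl}-6-(propan-2-yl)cyclohex-2-en-1-yl]methanol
Conditions: Bu4NF, THF, 0 °C → rt
Reagents that add atoms: none
Why: Fluoride-mediated desilylation frees the primary alcohol while the PMB ether and the alkene are unaffected.

Step 7
Reactants: 13 [(1R,6R)-3-{[(4-methoxybenzyl)oxy]methyl}-6-(propan-2-yl)cyclohex-2-en-1-yl]methanol
Product: 14 (1R,6R)-3-{[(4-methoxybenzyl)oxy]methyl}-6-(propan-2-yl)cyclohex-2-ene-1-carbaldehyde
Conditions: TEMPO (10 mol%), PhI(OAc)2, CH2Cl2, rt; used at once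
Reagents that add atoms: none
Why: Oxoammonium (TEMPO) oxidation of the primary alcohol stops at the aldehyde under nearly neutral conditions, which should preserve the α-stereocentre of this β,γ-unsaturated aldehyde.

Step 8
Reactants: 14 (1R,6R)-3-{[(4-methoxybenzyl)oxy]methyl}-6-(propan-2-yl)cyclohex-2-ene-1-carbaldehyde; 6 ethyl 2-(diethoxyphosphoryl)acrylate
Product: 16 ethyl (2E)-2-{[(4-methoxybenzyl)oxy]methyl}-3-[(1R,6R)-3-{[(4-methoxybenzyl)oxy]methyl}-6-(propan-2-yl)cyclohex-2-en-1-yl]prop-2-enoate, via sodium phosphonate carbanion 15 (not isolated)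
Conditions: 4-methoxybenzyl alcohol, NaH, THF, 0 °C; 6, −78 °C; then 14, −78 → 0 °C
Reagents that add atoms: 4-methoxybenzyl alcohol (COc1ccc(CO)cc1)
Why: Oxa-Michael addition of the alkoxide to the phosphonoacrylate gives carbanion 15, whose Horner–Wadsworth–Emmons reaction with the α-branched aldehyde should favour the E-trisubstituted enoate (ester trans to the ring), the minor Z isomer being removed by chromatography.

Step 9
Reactants: 16 ethyl (2E)-2-{[(4-methoxybenzyl)oxy]methyl}-3-[(1R,6R)-3-{[(4-methoxybenzyl)oxy]methyl}-6-(propan-2-yl)cyclohex-2-en-1-yl]prop-2-enoate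
Product: 17 (2E)-2-{[(4-methoxybenzyl)oxy]methyl}-3-[(1R,6R)-3-{[(4-methoxybenzyl)oxy]methyl}-6-(propan-2-yl)cyclohex-2-en-1-yl]prop-2-enoic acid (Q–OH)
Conditions: LiOH, THF/MeOH/H2O, rt; then 1 M HCl to pH 4
Reagents that add atoms: lithium hydroxide ([Li+].[OH-])
Why: Saponification of the ethyl ester; the PMB ethers and the skipped diene should tolerate hydroxide at room temperature.

Step 10
Reactants: 18 3-methylbutanal; 19 but-3-en-2-one
Product: 20 (2R)-5-oxo-2-(propan-2-yl)hexanal
Conditions: (R)-α,α-diphenylprolinol methyl ether (5 mol%), ethyl 3,4-dihydroxybenzoate (20 mol%), neat, 4 °C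
Reagents that add atoms: none
Why: Enamine-mediated Michael addition to the enone, in which the (R)-diarylprolinol ether shields one enamine face and sets the (R) centre.

Step 11
Reactants: 20 (2R)-5-oxo-2-(propan-2-yl)hexanal
Product: 21 (4R)-4-(propan-2-yl)cyclohex-2-en-1-one ((R)-cryptone)
Conditions: LiOH (10 mol%), i-PrOH, rt
Reagents that add atoms: none
Why: Intramolecular aldol condensation of the methyl ketone onto the aldehyde gives the cyclohexenone, and the mild base should not racemise the γ-centre.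

Step 12
Reactants: 21 (4R)-4-(propan-2-yl)cyclohex-2-en-1-one
Product: 24 (2R,3R,4R)-3-ethenyl-4-(propan-2-yl)-2-{[(triethylsilyl)oxy]methyl}cyclohexan-1-one, via magnesium enolate 22 (not isolated), via magnesium aldolate 23 (not isolated)
Conditions: CH2=CHMgBr, CuBr·SMe2 (20 mol%), THF, −78 → −40 °C; monomeric CH2O in THF, −78 °C; Et3SiCl, DMAP (cat.), −78 → 0 °C
Reagents that add atoms: vinylmagnesium bromide (C=C[Mg]Br); formaldehyde (C=O); chlorotriethylsilane (CC[Si](Cl)(CC)CC)
Why: Copper-catalysed conjugate addition anti to the C4 isopropyl group sets C3, the regiodefined enolate 22 undergoes aldol addition to formaldehyde anti to the new vinyl group to set C2 (all-equatorial trans,trans array), and aldolate 23 is silylated in situ.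

Step 13
Reactants: 24 (2R,3R,4R)-3-ethenyl-4-(propan-2-yl)-2-{[(triethylsilyl)oxy]methyl}cyclohexan-1-one
Product: 25 (3S,4R,5R,6R)-5-ethenyl-6-(propan-2-yl)-4-{[(triethylsilyl)oxy]methyl}-1-oxaspiro[2.5]octane
Conditions: Me3S+ I−, n-BuLi, THF, −10 °C; then 24, −10 → 20 °C
Reagents that add atoms: trimethylsulfonium iodide (C[S+](C)C.[I-])
Why: Corey–Chaykovsky epoxidation, in which the small sulfonium ylide adds irreversibly from the axial direction of the chair ketone, should place the CH2 axial and the oxygen equatorial (trans to the C4 substituent), as the target requires.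

Step 14
Reactants: 25 (3S,4R,5R,6R)-5-ethenyl-6-(propan-2-yl)-4-{[(triethylsilyl)oxy]methyl}-1-oxaspiro[2.5]octane; 17 acid Q–OH
Product: 26 [(1S,2R,3R,4R)-3-ethenyl-1-hydroxy-4-(propan-2-yl)-2-{[(triethylsilyl)oxy]methyl}cyclohexyl]methyl ester of 17 (Q–O–CH2–)
Conditions: Cs2CO3 (0.2 equiv), DMF, 80 °C
Reagents that add atoms: none
Why: Base-catalysed epoxide opening by the carboxylate occurs by SN2 attack at the unsubstituted epoxide carbon, so the tertiary C–O bond and its configuration are untouched and the primary ester forms without protecting the tertiary alcohol.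

Step 15
Reactants: 26 triethylsilyl ether
Product: 27 [(1S,2R,3R,4R)-3-ethenyl-1-hydroxy-2-(hydroxymethyl)-4-(propan-2-yl)cyclohexyl]methyl ester of 17
Conditions: PPTS (cat.), MeOH, 0 °C → rt
Reagents that add atoms: none
Why: Mild acidic methanolysis removes the triethylsilyl ether while PMB ethers, the ester and the tertiary alcohol are stable.

Step 16
Reactants: 27 diol
Product: 28 (1S,2S,5R,6R)-6-ethenyl-2-hydroxy-5-(propan-2-yl)-2-[(Q-oxy)methyl]cyclohexane-1-carboxylic acid
Conditions: TEMPO (20 mol%), PhI(OAc)2 (2.5 equiv), MeCN/H2O, rt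
Reagents that add atoms: water (O)
Why: Oxoammonium oxidation in aqueous medium takes the primary alcohol through the aldehyde hydrate to the acid, and the tertiary alcohol, PMB ethers and alkenes should not be oxidised.

Step 17
Reactants: 28 hydroxy acid; 29 tert-butyl 2-(bromomethyl)acrylate
Product: 30 2-(tert-butoxycarbonyl)prop-2-en-1-yl (1S,2S,5R,6R)-6-ethenyl-2-hydroxy-5-(propan-2-yl)-2-[(Q-oxy)methyl]cyclohexane-1-carboxylate
Conditions: K2CO3, DMF, 0 °C → rt
Reagents that add atoms: none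
Why: Carboxylate O-alkylation by the allylic bromide (SN2 and SN2′ give the same ester) avoids activating the hindered acid, and the tertiary alcohol does not react.

Step 18
Reactants: 30 diene
Product: 31 tert-butyl (5aS,6R,9S,9aS)-9-hydroxy-1-oxo-6-(propan-2-yl)-9-[(Q-oxy)methyl]-1,3,5a,6,7,8,9,9a-octahydro-2-benzoxepine-4-carboxylate
Conditions: second-generation Hoveyda–Grubbs catalyst (10 mol%), toluene (2 mM), 80 °C
Reagents that add atoms: none
Why: Ring-closing metathesis between the vinyl group and the 1,1-disubstituted acrylate closes the seven-membered lactone (ring C) trans-fused to ring A; the trisubstituted alkenes of the acyl half should be inert.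

Step 19
Reactants: 31 bis-PMB ether
Product: 32 tert-butyl (5aS,6R,9S,9aS)-9-hydroxy-9-({[(2E)-2-(hydroxymethyl)-3-[(1R,6R)-3-(hydroxymethyl)-6-(propan-2-yl)cyclohex-2-en-1-yl]prop-2-enoyl]oxy}methyl)-1-oxo-6-(propan-2-yl)-1,3,5a,6,7,8,9,9a-octahydro-2-benzoxepine-4-carboxylate
Conditions: DDQ (2.5 equiv), CH2Cl2/pH 7 buffer, 0 °C
Reagents that add atoms: none
Why: Oxidative cleavage of both 4-methoxybenzyl ethers by DDQ (benzylic hydride abstraction, hydrolysis of the hemiacetal) under buffered conditions that spare the esters and alkenes.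

Step 20
Reactants: 32 tert-butyl ester triol
Product: 34 (5aS,6R,9S,9aS)-9-hydroxy-9-({[(2E)-2-(hydroxymethyl)-3-[(1R,6R)-3-(hydroxymethyl)-6-(propan-2-yl)cyclohex-2-en-1-yl]prop-2-enoyl]oxy}methyl)-1-oxo-6-(propan-2-yl)-1,3,5a,6,7,8,9,9a-octahydro-2-benzoxepine-4-carboxylic acid (the target), via persilylated ester 33 (not isolated)
Conditions: Me3SiOTf, 2,6-lutidine, CH2Cl2, 0 °C; then MeOH, aqueous citric acid, rt
Reagents that add atoms: none
Why: Silyl triflate converts the tert-butyl ester into the silyl ester with loss of isobutene and silylates the three hydroxyls (33), and mild acidic methanolysis then cleaves all Si–O bonds without acid strong enough to ionise the tertiary or allylic alcohols.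

Compound list
1 | 2-methylpropanal | CC(C)C=O | starting material
2 | nitromethane | C[N+](=O)[O-] | starting material
3 | 3-methyl-1-nitrobutan-2-ol (racemic) | CC(C)C(O)C[N+](=O)[O-] | intermediate
4 | (E)-3-methyl-1-nitrobut-1-ene | CC(C)/C=C/[N+](=O)[O-] | intermediate
5 | 3-[(tert-butyldimethylsilyl)oxy]propanal | O=CCCO[Si](C)(C)C(C)(C)C | starting material
6 | ethyl 2-(diethoxyphosphoryl)acrylate | C=C(C(=O)OCC)P(=O)(OCC)OCC | starting material
7 | (2S,3R)-2-({[tert-butyl(dimethyl)silyl]oxy}methyl)-4-methyl-3-(nitromethyl)pentanal | O=C[C@H](CO[Si](C)(C)C(C)(C)C)[C@@H](C(C)C)C[N+](=O)[O-] | intermediate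
8 | ethyl (5R,6S)-6-({[tert-butyl(dimethyl)silyl]oxy}methyl)-2-(diethoxyphosphoryl)-4-nitro-7-oxo-5-(propan-2-yl)heptanoate (epimers at C2 and C4) | O=C[C@H](CO[Si](C)(C)C(C)(C)C)[C@@H](C(C)C)C(CC(C(=O)OCC)P(=O)(OCC)OCC)[N+](=O)[O-] | intermediate
9 | ethyl (3S,4R,5RS)-3-({[tert-butyl(dimethyl)silyl]oxy}methyl)-5-nitro-4-(propan-2-yl)cyclohex-1-ene-1-carboxylate | CCOC(=O)C1=C[C@H](CO[Si](C)(C)C(C)(C)C)[C@@H](C(C)C)C([N+](=O)[O-])C1 | intermediate
10 | ethyl (3R,4R)-3-({[tert-butyl(dimethyl)silyl]oxy}methyl)-4-(propan-2-yl)cyclohex-1-ene-1-carboxylate | CCOC(=O)C1=C[C@H](CO[Si](C)(C)C(C)(C)C)[C@@H](C(C)C)CC1 | intermediate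
11 | [(3R,4R)-3-({[tert-butyl(dimethyl)silyl]oxy}methyl)-4-(propan-2-yl)cyclohex-1-en-1-yl]methanol | OCC1=C[C@H](CO[Si](C)(C)C(C)(C)C)[C@@H](C(C)C)CC1 | intermediate
12 | tert-butyl{[(1R,6R)-3-{[(4-methoxybenzyl)oxy]methyl}-6-(propan-2-yl)cyclohex-2-en-1-yl]methoxy}dimethylsilane | COc1ccc(COCC2=C[C@H](CO[Si](C)(C)C(C)(C)C)[C@@H](C(C)C)CC2)cc1 | intermediate
13 | [(1R,6R)-3-{[(4-methoxybenzyl)oxy]methyl}-6-(propan-2-yl)cyclohex-2-en-1-yl]methanol | COc1ccc(COCC2=C[C@H](CO)[C@@H](C(C)C)CC2)cc1 | intermediate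
14 | (1R,6R)-3-{[(4-methoxybenzyl)oxy]methyl}-6-(propan-2-yl)cyclohex-2-ene-1-carbaldehyde | COc1ccc(COCC2=C[C@H](C=O)[C@@H](C(C)C)CC2)cc1 | intermediate
15 | sodium salt of the carbanion of ethyl 2-(diethoxyphosphoryl)-3-[(4-methoxybenzyl)oxy]propanoate | [Na+].CCOC(=O)[C-](COCc1ccc(OC)cc1)P(=O)(OCC)OCC | intermediate
16 | ethyl (2E)-2-{[(4-methoxybenzyl)oxy]methyl}-3-[(1R,6R)-3-{[(4-methoxybenzyl)oxy]methyl}-6-(propan-2-yl)cyclohex-2-en-1-yl]prop-2-enoate | CCOC(=O)/C(=C/[C@H]1C=C(COCc2ccc(OC)cc2)CC[C@@H]1C(C)C)COCc1ccc(OC)cc1 | intermediate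
17 | (2E)-2-{[(4-methoxybenzyl)oxy]methyl}-3-[(1R,6R)-3-{[(4-methoxybenzyl)oxy]methyl}-6-(propan-2-yl)cyclohex-2-en-1-yl]prop-2-enoic acid (Q–OH) | OC(=O)/C(=C/[C@H]1C=C(COCc2ccc(OC)cc2)CC[C@@H]1C(C)C)COCc1ccc(OC)cc1 | intermediate
18 | 3-methylbutanal | CC(C)CC=O | starting material
19 | but-3-en-2-one | CC(=O)C=C | starting material
20 | (2R)-5-oxo-2-(propan-2-yl)hexanal | O=C[C@@H](C(C)C)CCC(C)=O | intermediate
21 | (4R)-4-(propan-2-yl)cyclohex-2-en-1-one | CC(C)[C@H]1CCC(=O)C=C1 | intermediate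
22 | bromomagnesium enolate of (3R,4R)-3-ethenyl-4-(propan-2-yl)cyclohexanone | CC(C)[C@H]1CCC(O[Mg]Br)=C[C@@H]1C=C | intermediate
23 | bromomagnesium alkoxide of (2R,3R,4R)-3-ethenyl-2-(hydroxymethyl)-4-(propan-2-yl)cyclohexan-1-one | CC(C)[C@H]1CCC(=O)[C@@H](CO[Mg]Br)[C@@H]1C=C | intermediate
24 | (2R,3R,4R)-3-ethenyl-4-(propan-2-yl)-2-{[(triethylsilyl)oxy]methyl}cyclohexan-1-one | CC(C)[C@H]1CCC(=O)[C@@H](CO[Si](CC)(CC)CC)[C@@H]1C=C | intermediate
25 | (3S,4R,5R,6R)-5-ethenyl-6-(propan-2-yl)-4-{[(triethylsilyl)oxy]methyl}-1-oxaspiro[2.5]octane | CC(C)[C@H]1CC[C@@]2(CO2)[C@@H](CO[Si](CC)(CC)CC)[C@@H]1C=C | intermediate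
26 | [(1S,2R,3R,4R)-3-ethenyl-1-hydroxy-4-(propan-2-yl)-2-{[(triethylsilyl)oxy]methyl}cyclohexyl]methyl ester of 17 | CC(C)[C@H]1CC[C@@](O)(COC(=O)/C(=C/[C@H]2C=C(COCc3ccc(OC)cc3)CC[C@@H]2C(C)C)COCc2ccc(OC)cc2)[C@@H](CO[Si](CC)(CC)CC)[C@@H]1C=C | intermediate
27 | [(1S,2R,3R,4R)-3-ethenyl-1-hydroxy-2-(hydroxymethyl)-4-(propan-2-yl)cyclohexyl]methyl ester of 17 | CC(C)[C@H]1CC[C@@](O)(COC(=O)/C(=C/[C@H]2C=C(COCc3ccc(OC)cc3)CC[C@@H]2C(C)C)COCc2ccc(OC)cc2)[C@@H](CO)[C@@H]1C=C | intermediate
28 | (1S,2S,5R,6R)-6-ethenyl-2-hydroxy-5-(propan-2-yl)-2-[(Q-oxy)methyl]cyclohexane-1-carboxylic acid | CC(C)[C@H]1CC[C@@](O)(COC(=O)/C(=C/[C@H]2C=C(COCc3ccc(OC)cc3)CC[C@@H]2C(C)C)COCc2ccc(OC)cc2)[C@@H](C(=O)O)[C@@H]1C=C | intermediate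
29 | tert-butyl 2-(bromomethyl)acrylate | C=C(CBr)C(=O)OC(C)(C)C | starting material
30 | 2-(tert-butoxycarbonyl)prop-2-en-1-yl (1S,2S,5R,6R)-6-ethenyl-2-hydroxy-5-(propan-2-yl)-2-[(Q-oxy)methyl]cyclohexane-1-carboxylate | CC(C)[C@H]1CC[C@@](O)(COC(=O)/C(=C/[C@H]2C=C(COCc3ccc(OC)cc3)CC[C@@H]2C(C)C)COCc2ccc(OC)cc2)[C@@H](C(=O)OCC(=C)C(=O)OC(C)(C)C)[C@@H]1C=C | intermediate
31 | tert-butyl (5aS,6R,9S,9aS)-9-hydroxy-1-oxo-6-(propan-2-yl)-9-[(Q-oxy)methyl]-1,3,5a,6,7,8,9,9a-octahydro-2-benzoxepine-4-carboxylate | CC(C)[C@H]1CC[C@@](O)(COC(=O)/C(=C/[C@H]2C=C(COCc3ccc(OC)cc3)CC[C@@H]2C(C)C)COCc2ccc(OC)cc2)[C@H]2C(=O)OCC(C(=O)OC(C)(C)C)=C[C@H]12 | intermediate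
32 | tert-butyl ester of the target (both hydroxymethyl groups and the tertiary hydroxyl free) | CC(C)[C@H]1CC[C@@](O)(COC(=O)/C(=C/[C@H]2C=C(CO)CC[C@@H]2C(C)C)CO)[C@H]2C(=O)OCC(C(=O)OC(C)(C)C)=C[C@H]12 | intermediate
33 | trimethylsilyl ester of the target with all three hydroxyls as trimethylsilyl ethers | CC(C)[C@H]1CC[C@@](O[Si](C)(C)C)(COC(=O)/C(=C/[C@H]2C=C(CO[Si](C)(C)C)CC[C@@H]2C(C)C)CO[Si](C)(C)C)[C@H]2C(=O)OCC(C(=O)O[Si](C)(C)C)=C[C@H]12 | intermediate
34 | (5aS,6R,9S,9aS)-9-hydroxy-9-({[(2E)-2-(hydroxymethyl)-3-[(1R,6R)-3-(hydroxymethyl)-6-(propan-2-yl)cyclohex-2-en-1-yl]prop-2-enoyl]oxy}methyl)-1-oxo-6-(propan-2-yl)-1,3,5a,6,7,8,9,9a-octahydro-2-benzoxepine-4-carboxylic acid | CC(C)[C@H]1CC[C@@](O)(COC(=O)/C(=C/[C@H]2C=C(CO)CC[C@@H]2C(C)C)CO)[C@H]2C(=O)OCC(C(=O)O)=C[C@H]12 | target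

Total step count: 20. Longest linear sequence: 16 steps (steps 1–9, then steps 14–20).

Steps most likely to fail

Risk 1, step 2 (key step). Under Cs2CO3 the aldehyde α-centre (C3′) may epimerise, or the nitronate adduct may revert before the olefination, eroding the trans C3′/C4′ relation and the yield. The fallback sets out from 7, which is isolated by stopping step 2 after the first Michael stage. With the same amine catalyst, benzoic acid and acrolein in toluene, 7 should undergo nitro-Michael addition to the iminium ion and intramolecular aldol condensation, closing the same C1′=C2′ bond without carbonate base and giving (3S,4R,5RS)-3-({[tert-butyl(dimethyl)silyl]oxy}methyl)-5-nitro-4-(propan-2-yl)cyclohex-1-ene-1-carbaldehyde F1. Luche reduction (NaBH4, CeCl3, MeOH) would give [(3S,4R,5RS)-3-({[tert-butyl(dimethyl)silyl]oxy}methyl)-5-nitro-4-(propan-2-yl)cyclohex-1-en-1-yl]methanol F2, and radical denitration (Bu3SnH, AIBN, toluene, 110 °C) returns to the route at 11.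

Risk 2, step 14. SN2 attack of the weakly nucleophilic carboxylate at the axial, neopentyl-type epoxide carbon may be slow, so that thermal isomerisation of 17 or loss of the silyl ether competes. The fallback sets out from 25. Small, excess hydroxide (KOH, DMSO/H2O, 80 °C) should open the epoxide at the CH2 to give (1S,2R,3R,4R)-3-ethenyl-1-(hydroxymethyl)-4-(propan-2-yl)-2-{[(triethylsilyl)oxy]methyl}cyclohexan-1-ol F3. Acid 17 is activated as its mixed anhydride with 2,4,6-trichlorobenzoic acid F4 (2,4,6-trichlorobenzoyl chloride, Et3N), and Yamaguchi esterification (DMAP, toluene) should acylate only the primary hydroxyl of F3, coming back to the route at 26.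

Risk 3, step 8. The phosphonate carbanion may deprotonate the β,γ-unsaturated aldehyde (epimerisation at C1 or migration of the ring alkene into conjugation), and E selectivity may be incomplete. The fallback sets out from 14. A neutral Wittig reaction with ethyl bromo(triphenylphosphoranylidene)acetate should give ethyl (2Z)-2-bromo-3-[(1R,6R)-3-{[(4-methoxybenzyl)oxy]methyl}-6-(propan-2-yl)cyclohex-2-en-1-yl]prop-2-enoate F5 (ester trans to the ring). Stille coupling with (tributylstannyl)methanol and Pd(PPh3)4 should replace bromine with retention to give ethyl (2E)-2-(hydroxymethyl)-3-[(1R,6R)-3-{[(4-methoxybenzyl)oxy]methyl}-6-(propan-2-yl)cyclohex-2-en-1-yl]prop-2-enoate F6. Etherification with 4-methoxybenzyl trichloroacetimidate (camphorsulfonic acid, cat.) comes back to the route at 16.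

Further compounds
F1 | step 2 | (3S,4R,5RS)-3-({[tert-butyl(dimethyl)silyl]oxy}methyl)-5-nitro-4-(propan-2-yl)cyclohex-1-ene-1-carbaldehyde | O=CC1=C[C@H](CO[Si](C)(C)C(C)(C)C)[C@@H](C(C)C)C([N+](=O)[O-])C1
F2 | step 2 | [(3S,4R,5RS)-3-({[tert-butyl(dimethyl)silyl]oxy}methyl)-5-nitro-4-(propan-2-yl)cyclohex-1-en-1-yl]methanol | OCC1=C[C@H](CO[Si](C)(C)C(C)(C)C)[C@@H](C(C)C)C([N+](=O)[O-])C1
F3 | step 14 | (1S,2R,3R,4R)-3-ethenyl-1-(hydroxymethyl)-4-(propan-2-yl)-2-{[(triethylsilyl)oxy]methyl}cyclohexan-1-ol | CC(C)[C@H]1CC[C@@](O)(CO)[C@@H](CO[Si](CC)(CC)CC)[C@@H]1C=C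
F4 | step 14 | mixed anhydride of 17 with 2,4,6-trichlorobenzoic acid | O=C(OC(=O)/C(=C/[C@H]1C=C(COCc2ccc(OC)cc2)CC[C@@H]1C(C)C)COCc1ccc(OC)cc1)c1c(Cl)cc(Cl)cc1Cl
F5 | step 8 | ethyl (2Z)-2-bromo-3-[(1R,6R)-3-{[(4-methoxybenzyl)oxy]methyl}-6-(propan-2-yl)cyclohex-2-en-1-yl]prop-2-enoate | CCOC(=O)/C(=C/[C@H]1C=C(COCc2ccc(OC)cc2)CC[C@@H]1C(C)C)Br
F6 | step 8 | ethyl (2E)-2-(hydroxymethyl)-3-[(1R,6R)-3-{[(4-methoxybenzyl)oxy]methyl}-6-(propan-2-yl)cyclohex-2-en-1-yl]prop-2-enoate | CCOC(=O)/C(=C/[C@H]1C=C(COCc2ccc(OC)cc2)CC[C@@H]1C(C)C)CO
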